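The central benzene ring of the p-terphenyl is hexasubstituted: the two aryl-bearing carbons (C3, C6) are para, and the four oxygenated carbons form two adjacent pairs (C1/C2 benzoates, C4/C5 hydroxyls). A chromium carbene [3+2+1] benzannulation assembles this ring in one operation from an alkenyl(benzyloxy)carbene complex (C4, C5, C6), an aryl siloxyalkyne (C3, C2) and one CO ligand (C1). It delivers the two oxygen pairs differently protected. The precursor is a pentacarbonylchromium carbene whose carbene carbon carries a benzyloxy group and a (Z)-1-(benzyloxy)-2-[4-(benzyloxy)phenyl]vinyl group.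

Key step: step 6

Remark: the central ring is numbered as in the target SMILES (C1, C2 benzoate carbons; C3, C6 aryl carbons; C4, C5 hydroxyl carbons). Tributyltin hydride, benzyl chloromethyl ether, Cr(CO)6, 4-(benzyloxy)benzaldehyde and 1-(benzyloxy)-4-ethynylbenzene are taken as purchasable.

Step 1
Reactants: 1 tributyltin hydride (Bu3SnH); 2 benzyl chloromethyl ether
Product: 4 tributyl[(benzyloxy)methyl]stannane, via tributylstannyllithium 3 (not isolated)
Conditions: LiN(iPr)2, THF, 0 °C; then 2, −78 → 20 °C
Reagents that add atoms: none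
Why: Deprotonation of Bu3SnH gives the stannyl anion, which displaces chloride from the reactive α-chloro ether (SN2 alkylation of a stannyllithium), a standard entry to α-alkoxymethylstannanes.

Step 2
Reactants: 4 tributyl[(benzyloxy)methyl]stannane; 5 chromium hexacarbonyl, Cr(CO)6
Product: 8 tetramethylammonium pentacarbonyl[2-(benzyloxy)acetyl]chromate, via (benzyloxy)methyllithium 6 (not isolated), via lithium acylchromate 7 (not isolated)
Conditions: n-BuLi, THF, −78 °C; Cr(CO)6, THF, −78 → −20 °C; Me4NBr, H2O, 20 °C
Reagents that add atoms: tetramethylammonium bromide, C[N+](C)(C)C.[Br-]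
Why: Tin–lithium exchange releases (benzyloxy)methyllithium at −78 °C, where it is stable, and its addition to a CO ligand of Cr(CO)6 (acylmetalate stage of the Fischer carbene synthesis) followed by cation metathesis should give the air-stable ammonium acylchromate.

Step 3
Reactants: 8 tetramethylammonium pentacarbonyl[2-(benzyloxy)acetyl]chromate
Product: 10 pentacarbonyl[(benzyloxy)(benzyloxymethyl)carbene]chromium, via acetoxycarbene complex 9 (not isolated)
Conditions: AcBr, CH2Cl2, −40 °C; then BnOH, −40 → 0 °C
Reagents that add atoms: benzyl alcohol, OCc1ccccc1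
Why: O-Acylation of the acylchromate gives an electrophilic acyloxycarbene in which benzyl alcohol replaces acetate by addition–elimination at the carbene carbon (acyloxycarbene alcoholysis), the usual way to alkoxycarbene complexes that cannot be made by direct O-alkylation.

Step 4
Reactants: 10 pentacarbonyl[(benzyloxy)(benzyloxymethyl)carbene]chromium; 11 4-(benzyloxy)benzaldehyde
Product: 12 pentacarbonyl{(benzyloxy)[(Z)-1-(benzyloxy)-2-[4-(benzyloxy)phenyl]vinyl]carbene}chromium
Conditions: Et3N, Me3SiCl, Et2O, 20 °C
Reagents that add atoms: none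
Why: The CH2 between the carbene carbon and the ether oxygen is acidic enough for Et3N, the carbanion adds to the non-enolisable aldehyde, Me3SiCl traps the aldolate and E1cB loss of silanolate gives the conjugated alkenylcarbene (aldol condensation of an alkoxycarbene complex), with the aryl group trans to the bulky chromium carbene unit under thermodynamic control.

Step 5
Reactants: 13 1-(benzyloxy)-4-ethynylbenzene
Product: 16 {[4-(benzyloxy)phenyl]ethynyloxy}triisopropylsilane, via lithium acetylide 14 (not isolated), via lithium ynolate 15 (not isolated)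
Conditions: LiN(SiMe3)2, tBuOOH, THF, −78 °C; 13, −78 → 0 °C; iPr3SiOTf, −78 → 0 °C
Reagents that add atoms: tert-butyl hydroperoxide, CC(C)(C)OO; triisopropylsilyl trifluoromethanesulfonate, CC(C)[Si](OS(=O)(=O)C(F)(F)F)(C(C)C)C(C)C
Why: Electrophilic oxygen transfer from LiOOtBu to the lithium acetylide gives the ynolate, which the bulky silyl triflate captures on oxygen (acetylide oxidation–O-silylation route to siloxyalkynes), and the amide base spares the benzyl ether from metalation.

Step 6
Reactants: 12 pentacarbonyl{(benzyloxy)[(Z)-1-(benzyloxy)-2-[4-(benzyloxy)phenyl]vinyl]carbene}chromium; 16 {[4-(benzyloxy)phenyl]ethynyloxy}triisopropylsilane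
Product: 18 3,4-bis(benzyloxy)-2,5-bis[4-(benzyloxy)phenyl]-6-[(triisopropylsilyl)oxy]phenol, via tricarbonylchromium arene complex 17 (not isolated)
Conditions: 16 (1.5 equiv), THF, 55 °C, Ar, dark; then air, MeCN, 20 °C
Reagents that add atoms: none
Why: Proposed new method: thermal loss of one CO from 12 opens a coordination site for alkyne 16, whose nucleophilic aryl-bearing carbon bonds to the electrophilic carbene carbon, so that insertion gives a chromium-bound dienylcarbene with the siloxy group on the new carbene carbon; migration of a CO ligand onto this carbon gives a complexed dienylketene, which cyclises and tautomerises to the phenol, first obtained as its Cr(CO)3 complex 17 and released by air. The closest known reactions are the Dötz benzannulation of alkenyl(alkoxy)carbene chromium complexes with ordinary alkynes, the polarity-controlled insertion of ynamines into such complexes, and the carbonylative cyclisation of dienyl(alkoxy)carbene chromium complexes to ortho-alkoxyphenols. The single new ring, the central benzene ring, is closed by 6π-electrocyclisation of the dienylketene (ketene carbon to the styryl CH carbon) followed by enolisation, and no stereocentre is formed. The step needs regioselectivity (aryl carbon to carbene carbon, siloxy carbon to CO), which the ynol-ether polarisation should secure, and the (Z)-geometry of 12 places only hydrogen on the inside of the closing triene. If CO insertion at the siloxy-stabilised carbene is slow, irradiation with visible light under CO (1 atm) should drive it, and an oxidative work-up with (NH4)2Ce(NO3)6 is avoided because 18 is a para-alkoxyphenol.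

Step 7
Reactants: 18 3,4-bis(benzyloxy)-2,5-bis[4-(benzyloxy)phenyl]-6-[(triisopropylsilyl)oxy]phenol
Product: 20 4,5-bis(benzyloxy)-3,6-bis[4-(benzyloxy)phenyl]-1,2-phenylene dibenzoate, via catechol 19 (not isolated)
Conditions: Bu4NF, THF, 0 °C, Ar; then BzCl, Et3N, DMAP, 0 → 20 °C
Reagents that add atoms: benzoyl chloride, O=C(Cl)c1ccccc1
Why: Fluoride-induced Si–O cleavage liberates the catechol as its ammonium phenoxide, and DMAP-catalysed O-acylation of both phenolic oxygens in the same flask (desilylation–esterification) avoids handling the oxidation-prone electron-rich catechol.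

Step 8
Reactants: 20 4,5-bis(benzyloxy)-3,6-bis[4-(benzyloxy)phenyl]-1,2-phenylene dibenzoate
Product: 21 4,5-dihydroxy-3,6-bis(4-hydroxyphenyl)-1,2-phenylene dibenzoate (CNP0216579.0)
Conditions: H2 (1 atm), Pd/C, EtOAc/THF, 20 °C
Reagents that add atoms: none
Why: Catalytic hydrogenolysis over Pd/C cleaves the four benzyl aryl ethers while aryl benzoates are inert, and no liberated hydroxyl sits next to an ester-bearing carbon, so acyl migration is not expected.

Compound list
1 | tributyltin hydride (Bu3SnH) | CCCC[SnH](CCCC)CCCC | starting material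
2 | benzyl chloromethyl ether | ClCOCc1ccccc1 | starting material
3 | tributylstannyllithium (in situ) | [Li][Sn](CCCC)(CCCC)CCCC | intermediate
4 | tributyl[(benzyloxy)methyl]stannane | CCCC[Sn](CCCC)(CCCC)COCc1ccccc1 | intermediate
5 | chromium hexacarbonyl, Cr(CO)6 | O=C=[Cr](=C=O)(=C=O)(=C=O)(=C=O)=C=O | starting material
6 | (benzyloxy)methyllithium (in situ) | [Li]COCc1ccccc1 | intermediate
7 | lithium pentacarbonyl[2-(benzyloxy)acetyl]chromate (in situ) | [Li+].O=C=[Cr-](=C=O)(=C=O)(=C=O)(=C=O)C(=O)COCc1ccccc1 | intermediate
8 | tetramethylammonium pentacarbonyl[2-(benzyloxy)acetyl]chromate | C[N+](C)(C)C.O=C=[Cr-](=C=O)(=C=O)(=C=O)(=C=O)C(=O)COCc1ccccc1 | intermediate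
9 | pentacarbonyl[(acetoxy)(benzyloxymethyl)carbene]chromium (in situ) | O=C=[Cr](=C=O)(=C=O)(=C=O)(=C=O)=C(OC(C)=O)COCc1ccccc1 | intermediate
10 | pentacarbonyl[(benzyloxy)(benzyloxymethyl)carbene]chromium | O=C=[Cr](=C=O)(=C=O)(=C=O)(=C=O)=C(OCc1ccccc1)COCc1ccccc1 | intermediate
11 | 4-(benzyloxy)benzaldehyde | O=Cc1ccc(OCc2ccccc2)cc1 | starting material
12 | pentacarbonyl{(benzyloxy)[(Z)-1-(benzyloxy)-2-[4-(benzyloxy)phenyl]vinyl]carbene}chromium (aryl trans to the carbene carbon) | O=C=[Cr](=C=O)(=C=O)(=C=O)(=C=O)=C(OCc1ccccc1)/C(OCc1ccccc1)=C/c1ccc(OCc2ccccc2)cc1 | intermediate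
13 | 1-(benzyloxy)-4-ethynylbenzene | C#Cc1ccc(OCc2ccccc2)cc1 | starting material
14 | lithium [4-(benzyloxy)phenyl]acetylide (in situ) | [Li]C#Cc1ccc(OCc2ccccc2)cc1 | intermediate
15 | lithium 2-[4-(benzyloxy)phenyl]ethynolate (in situ) | [Li+].[O-]C#Cc1ccc(OCc2ccccc2)cc1 | intermediate
16 | {[4-(benzyloxy)phenyl]ethynyloxy}triisopropylsilane | CC(C)[Si](OC#Cc1ccc(OCc2ccccc2)cc1)(C(C)C)C(C)C | intermediate
17 | tricarbonylchromium complex of phenol 18 (in situ; Cr(CO)3 bound η6 to the central ring, written as two parts) | Oc1c(O[Si](C(C)C)(C(C)C)C(C)C)c(-c2ccc(OCc3ccccc3)cc2)c(OCc2ccccc2)c(OCc2ccccc2)c1-c1ccc(OCc2ccccc2)cc1.O=C=[Cr](=C=O)=C=O | intermediate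
18 | 3,4-bis(benzyloxy)-2,5-bis[4-(benzyloxy)phenyl]-6-[(triisopropylsilyl)oxy]phenol | Oc1c(O[Si](C(C)C)(C(C)C)C(C)C)c(-c2ccc(OCc3ccccc3)cc2)c(OCc2ccccc2)c(OCc2ccccc2)c1-c1ccc(OCc2ccccc2)cc1 | intermediate
19 | 4,5-bis(benzyloxy)-3,6-bis[4-(benzyloxy)phenyl]benzene-1,2-diol (in situ) | Oc1c(O)c(-c2ccc(OCc3ccccc3)cc2)c(OCc2ccccc2)c(OCc2ccccc2)c1-c1ccc(OCc2ccccc2)cc1 | intermediate
20 | 4,5-bis(benzyloxy)-3,6-bis[4-(benzyloxy)phenyl]-1,2-phenylene dibenzoate | O=C(Oc1c(OC(=O)c2ccccc2)c(-c2ccc(OCc3ccccc3)cc2)c(OCc2ccccc2)c(OCc2ccccc2)c1-c1ccc(OCc2ccccc2)cc1)c1ccccc1 | intermediate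
21 | 4,5-dihydroxy-3,6-bis(4-hydroxyphenyl)-1,2-phenylene dibenzoate | O=C(Oc1c(OC(=O)c2ccccc2)c(-c2ccc(O)cc2)c(O)c(O)c1-c1ccc(O)cc1)c1ccccc1 | target

Total step count: 8. Longest linear sequence: 7 steps (1, 2, 3, 4, 6, 7, 8); step 5 is a one-step side branch.

Steps most likely to fail

Step 6 (key step). What may go wrong: insertion of the siloxyalkyne with the reverse orientation, arrest at the heteroatom-stabilised dienylcarbene without CO insertion, or diversion of that carbene into five-membered-ring products. Fallback with known chemistry: the siloxyalkyne is replaced by an alkynylboronate, a class whose benzannulation with alkoxycarbene chromium complexes is established and should place boron next to the CO-derived phenol carbon; the boron then serves as a masked hydroxyl. The fallback sets out from alkyne 13 and uses carbene 12. Alkyne 13 is deprotonated (n-BuLi, THF, −78 °C) and borylated with 2-isopropoxy-4,4,5,5-tetramethyl-1,3,2-dioxaborolane, followed by HCl in Et2O, to give 2-{[4-(benzyloxy)phenyl]ethynyl}-4,4,5,5-tetramethyl-1,3,2-dioxaborolane F1. Heating F1 with 12 (THF, 50 °C, then air) should give 3,4-bis(benzyloxy)-2,5-bis[4-(benzyloxy)phenyl]-6-(4,4,5,5-tetramethyl-1,3,2-dioxaborolan-2-yl)phenol F2. Oxidation of the C–B bond (NaBO3·4H2O, THF/H2O, 20 °C) comes back to the route at catechol 19, which is benzoylated as in the second stage of step 7.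

Step 4. What may go wrong: reversible aldol addition with slow elimination at the hindered α-alkoxy carbon, or conjugate addition of the carbanion of 10 to product 12, leaving the condensation incomplete. Fallback: the one-pot equilibrium condensation is replaced by a directed aldol addition with an isolable adduct, followed by a separate elimination. It sets out from 10 and 11. Carbene 10 is deprotonated with n-BuLi (THF, −78 °C) and the anion is added to aldehyde 11 pre-complexed with BF3·OEt2, to give pentacarbonyl{(benzyloxy)[1-(benzyloxy)-2-[4-(benzyloxy)phenyl]-2-hydroxyethyl]carbene}chromium F3 as a mixture of diastereomers, both centres being lost afterwards. Mesylation and elimination (MeSO2Cl, Et3N, CH2Cl2, 0 °C) comes back to the route at 12.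

Step 2. What may go wrong: rearrangement or decomposition of the thermally fragile (benzyloxy)methyllithium before it adds to the sparingly soluble Cr(CO)6. Fallback: the polarity is inverted, with chromium as the nucleophile and the two-carbon unit as an acyl electrophile. It sets out from 5. Cr(CO)6 is reduced with C8K (2 equiv, THF, −78 °C) to dipotassium pentacarbonylchromate, K2Cr(CO)5 F4, which is acylated with commercial (benzyloxy)acetyl chloride to give potassium pentacarbonyl[2-(benzyloxy)acetyl]chromate F5. Cation exchange with Me4NBr in water comes back to the route at 8.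

Further compounds
F1 | step 6 | 2-{[4-(benzyloxy)phenyl]ethynyl}-4,4,5,5-tetramethyl-1,3,2-dioxaborolane | CC1(C)OB(C#Cc2ccc(OCc3ccccc3)cc2)OC1(C)C
F2 | step 6 | 3,4-bis(benzyloxy)-2,5-bis[4-(benzyloxy)phenyl]-6-(4,4,5,5-tetramethyl-1,3,2-dioxaborolan-2-yl)phenol | Oc1c(B2OC(C)(C)C(C)(C)O2)c(-c2ccc(OCc3ccccc3)cc2)c(OCc2ccccc2)c(OCc2ccccc2)c1-c1ccc(OCc2ccccc2)cc1
F3 | step 4 | pentacarbonyl{(benzyloxy)[1-(benzyloxy)-2-[4-(benzyloxy)phenyl]-2-hydroxyethyl]carbene}chromium (mixture of diastereomers) | O=C=[Cr](=C=O)(=C=O)(=C=O)(=C=O)=C(OCc1ccccc1)C(OCc1ccccc1)C(O)c1ccc(OCc2ccccc2)cc1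
F4 | step 2 | dipotassium pentacarbonylchromate, K2Cr(CO)5 | [K+].[K+].O=C=[Cr-2](=C=O)(=C=O)(=C=O)=C=O
F5 | step 2 | potassium pentacarbonyl[2-(benzyloxy)acetyl]chromate | [K+].O=C=[Cr-](=C=O)(=C=O)(=C=O)(=C=O)C(=O)COCc1ccccc1
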